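The seven-membered ring B is closed around a two-carbon ambiphile. In daucane numbering C1 is a quaternary carbon next to oxygenated C2, C10 is a carbinol and C8–C9 an oxirane. Read backwards, these are an enolate donor, an aldehyde acceptor, an ylide donor and a methyl ketone acceptor. In one flask the silyl enol ether of a ring A cyclopentanone, which carries a 3-oxobutyl chain on C5, meets (2-oxoethyl)diphenylsulfonium triflate. A Mukaiyama aldol addition forms C1–C10, then base releases the sulfonium ylide, which forms C8–C9 and the oxirane. Ring B and four stereocentres arise together. Ring A comes from the enantiomer of alpha-thujone by anti opening of its cyclopropane.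

Key step: step 11

Numbering (daucane): C1 ring-fusion C(CH3), C2 CH–OAc, C3 CH2, C4 C(OH)(i-Pr), C5 ring-fusion CH, C6 CH–O-aroyl, C7 CH2, C8 oxirane C(CH3), C9 oxirane CH, C10 CHOH; ring A = C1–C5, ring B = C1, C5–C10.

Assumption: read literally, the C8 and C9 tags of the target string place C7 and C10 trans on the oxirane. The route makes the ordinary cis-fused oxirane with its oxygen on the face of the C10 oxygen, so the chemistry would not give the literal trans-fused isomer. Every SMILES nevertheless keeps the tags of the target string at C8 and C9.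

Step 1
Reactants: 1 3-methylbut-1-yne
Product: 2 4-methylpent-2-ynal
Conditions: n-BuLi, THF, −78 °C; DMF, −78 to 0 °C; cold aq. HCl
Reagents that add atoms: N,N-dimethylformamide, CN(C)C=O
Why: Formylation of a lithium acetylide with DMF is the standard route to ynals and creates no stereocentre.

Step 2
Reactants: 2 4-methylpent-2-ynal; 3 (E)-crotylboronic acid pinacol ester
Product: 4 (3S,4S)-3,7-dimethyloct-1-en-5-yn-4-ol
Conditions: (S)-TRIP phosphoric acid (5 mol%), toluene, −30 °C; aqueous work-up
Reagents that add atoms: none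
Why: Phosphoric-acid-catalysed crotylboration runs through a closed chair transition state, so the E-crotyl geometry gives the anti pair and the catalyst enantiomer chosen for Si-face attack sets both centres as S.

Step 3
Reactants: 4 (3S,4S)-3,7-dimethyloct-1-en-5-yn-4-ol
Product: 5 (1R,4S,5S)-4-methyl-1-(propan-2-yl)bicyclo[3.1.0]hexan-3-one (enantiomer of natural alpha-thujone)
Conditions: PtCl2 (5 mol%), toluene, 80 °C
Reagents that add atoms: none
Why: The known cycloisomerisation of 5-en-1-yn-3-ols (alkyne activation, cyclopropanation by the alkene, 1,2-hydride shift from the carbinol carbon) gives the bicyclo[3.1.0]hexan-3-one, and the methyl stereocentre places the new cyclopropane on the face opposite to it.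

Step 4
Reactants: 5 (1R,4S,5S)-4-methyl-1-(propan-2-yl)bicyclo[3.1.0]hexan-3-one
Product: 7 (1R,4S,5R)-5-(hydroxymethyl)-4-methyl-1-(propan-2-yl)cyclopentane-1,3-diol (both C3 epimers), via chloromercurial 6 (not isolated)
Conditions: Hg(OCOCF3)2, THF/H2O, 0 °C; aq. NaCl; then NaBH4, O2, DMF, 0 °C
Reagents that add atoms: water, O; dioxygen, O=O; mercury bis(trifluoroacetate), FC(F)(F)C(=O)O[Hg]OC(=O)C(F)(F)F (atoms kept only in 6); sodium chloride, [Na+].[Cl-] (atoms kept only in 6)
Why: Oxymercuration of a cyclopropane puts divalent mercury on the least substituted carbon (C6) and water on the most substituted one (C4) with inversion, which sets the C4 hydroxyl trans to the C5–C6 bond, and oxidative demercuration then exchanges mercury for hydroxyl while borohydride also reduces the ketone to inconsequential epimers.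

Step 5
Reactants: 7 (1R,4S,5R)-5-(hydroxymethyl)-4-methyl-1-(propan-2-yl)cyclopentane-1,3-diol
Product: 8 (1S,2R,5S)-2-hydroxy-5-methyl-4-oxo-2-(propan-2-yl)cyclopentane-1-carbaldehyde
Conditions: Dess–Martin periodinane (2.5 equiv), NaHCO3, CH2Cl2, 0 °C
Reagents that add atoms: none
Why: Dess–Martin oxidation converts the primary and the secondary alcohol into aldehyde and ketone under neutral conditions that spare the tertiary alcohol and the epimerisable C5 centre.

Step 6
Reactants: 8 (1S,2R,5S)-2-hydroxy-5-methyl-4-oxo-2-(propan-2-yl)cyclopentane-1-carbaldehyde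
Product: 10 methyl (3R)-3-hydroxy-3-[(1R,2R,5S)-2-hydroxy-5-methyl-4-oxo-2-(propan-2-yl)cyclopentyl]propanoate, via trimethylsilyl ether 9 (not isolated)
Conditions: Ti(OiPr)4 (5 mol%), tridentate binaphthyl aminophenol salicylaldimine ligand (enantiomer for Re-face attack), 3,5-di-tert-butylsalicylic acid, Et2O, −10 °C; then 1 M HCl, THF
Reagents that add atoms: 1-methoxy-1-(trimethylsilyloxy)ethene, C=C(OC)O[Si](C)(C)C
Why: The catalytic asymmetric Mukaiyama acetate aldol addition takes the aldehyde and not the hindered ketone, and the ligand enantiomer that attacks the Re face overrides the Felkin–Anh bias and sets C6 as R.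

Step 7
Reactants: 10 methyl (3R)-3-hydroxy-3-[(1R,2R,5S)-2-hydroxy-5-methyl-4-oxo-2-(propan-2-yl)cyclopentyl]propanoate
Product: 11 methyl (3R)-3-[(1R,5R)-2-methyl-5-(propan-2-yl)-3,5-bis(triethylsilyloxy)cyclopent-2-en-1-yl]-3-(triethylsilyloxy)propanoate
Conditions: Et3SiOTf (4 equiv), Et3N, CH2Cl2, 0 °C to rt
Reagents that add atoms: triethylsilyl trifluoromethanesulfonate, CC[Si](CC)(CC)OS(=O)(=O)C(F)(F)F
Why: Silyl triflate with triethylamine silylates both alcohols and converts the only ketone into its thermodynamic, tetrasubstituted silyl enol ether (C1=C2), the ester being far less prone to enolise.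

Step 8
Reactants: 11 methyl (3R)-3-[(1R,5R)-2-methyl-5-(propan-2-yl)-3,5-bis(triethylsilyloxy)cyclopent-2-en-1-yl]-3-(triethylsilyloxy)propanoate
Product: 13 (4R)-4-[(1R,5R)-2-methyl-5-(propan-2-yl)-3,5-bis(triethylsilyloxy)cyclopent-2-en-1-yl]-4-(triethylsilyloxy)butan-2-one, via N-methoxy-N-methylamide 12 (not isolated)
Conditions: MeNH(OMe)·HCl, i-PrMgCl, THF, −20 °C; then MeMgBr, −20 to 0 °C; aq. NH4Cl
Reagents that add atoms: N,O-dimethylhydroxylamine hydrochloride, CNOC.Cl (atoms kept only in 12); methylmagnesium bromide, C[Mg]Br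
Why: Magnesium amide aminolysis followed by Grignard addition to the N-methoxy-N-methylamide stops at the ketone through the chelated tetrahedral intermediate, so the methyl ketone is unveiled only after the enol ether of the ring ketone is in place.

Step 9
Reactants: 14 diphenyl sulfide; 15 2-bromo-1,1-dimethoxyethane
Product: 16 (2,2-dimethoxyethyl)diphenylsulfonium trifluoromethanesulfonate
Conditions: AgOSO2CF3, CH2Cl2, 0 °C to rt, dark
Reagents that add atoms: silver trifluoromethanesulfonate, [Ag+].[O-]S(=O)(=O)C(F)(F)F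
Why: Silver-assisted S-alkylation of a diaryl sulfide by a primary bromide is the usual entry to alkyldiarylsulfonium salts and is driven by precipitation of silver bromide.

Step 10
Reactants: 16 (2,2-dimethoxyethyl)diphenylsulfonium trifluoromethanesulfonate
Product: 17 (2-oxoethyl)diphenylsulfonium trifluoromethanesulfonate
Conditions: aq. CF3SO3H (1 M), 60 °C; azeotropic drying with toluene, molecular sieves
Reagents that add atoms: water, O
Why: Acid hydrolysis of the dimethyl acetal frees the aldehyde, which as the salt of a non-basic anion should be as storable as the commercial formylmethylphosphonium salts.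

Step 11
Reactants: 13 (4R)-4-[(1R,5R)-2-methyl-5-(propan-2-yl)-3,5-bis(triethylsilyloxy)cyclopent-2-en-1-yl]-4-(triethylsilyloxy)butan-2-one; 17 (2-oxoethyl)diphenylsulfonium trifluoromethanesulfonate
Product: 19 8,9-epoxy-4,6,10-tris(triethylsilyloxy)daucan-2-one (trans-fused, all centres as in 24), via beta-silyloxy sulfonium triflate 18 (not isolated)
Conditions: Et3SiOTf (20 mol%), CH2Cl2, −78 to −40 °C; then KN(SiMe3)2 (1.05 equiv), THF, −78 to 0 °C
Reagents that add atoms: none
Why: Proposed new method: a silyl-triflate-catalysed Mukaiyama aldol addition of the C1=C2 enol ether to the strongly electrophilic aldehyde of 17 forms C1–C10 and moves the silyl group to O10 (18), then the amide base removes a C9 proton next to sulfur (far more acidic than any ketone alpha proton), the non-stabilised ylide adds to the C8 ketone and the alkoxide displaces diphenyl sulfide from C9; the closest known reaction types are the Mukaiyama aldol addition, the Corey–Chaykovsky epoxidation of ketones by diphenylsulfonium alkylides and the epoxy-annulation of amino ketones with vinylsulfonium salts, whose productive intermediate is the same kind of beta-heteroatom-substituted ylide. Ring B closes by 7-exo-trig addition of C9 to C8 and the oxirane by a 3-exo-tet displacement that needs O8 and sulfur antiperiplanar, which in a seven-membered ring means a trans-diaxial betaine and hence a cis-fused oxirane. C1 is set by approach of the aldehyde to the enol ether face opposite to the C5 side chain and the isopropyl group, which makes the ring fusion trans. C10 is set by the open antiperiplanar transition state in which the sulfoniomethyl group lies next to CH3-1 and not next to the branched C5. C9 and C8 are set by the bulky diphenylsulfonio group taking the position anti to the C10 silyloxy group, so that oxygen enters C9 from the face of O10 and CH3-8 ends on the opposite face. The step needs aldehyde-over-ketone selectivity in the aldol stage (secured by the cationic aldehyde and by the congestion of joining the fully substituted C1 to C8) and ylide formation without enolisation or lasting loss of silanolate (secured by one equivalent of base at low temperature and by the reversibility of that loss).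

Step 12
Reactants: 19 8,9-epoxy-4,6,10-tris(triethylsilyloxy)daucan-2-one
Product: 20 8,9-epoxy-4,6,10-tris(triethylsilyloxy)daucan-2-ol (hydroxyl cis to CH3-1)
Conditions: NaBH4, MeOH/THF, 0 °C
Reagents that add atoms: none
Why: In this borohydride reduction hydride reaches the C2 carbonyl from the face opposite to the angular methyl group, as in 17-oxo steroids, and gives the alcohol cis to CH3-1.

Step 13
Reactants: 20 8,9-epoxy-4,6,10-tris(triethylsilyloxy)daucan-2-ol
Product: 21 8,9-epoxy-4,6,10-tris(triethylsilyloxy)daucan-2-yl acetate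
Conditions: Ac2O, DMAP, pyridine, rt
Reagents that add atoms: acetic anhydride, CC(=O)OC(C)=O
Why: DMAP-catalysed acetylation meets a single free hydroxyl because all the others are silyl ethers.

Step 14
Reactants: 21 8,9-epoxy-4,6,10-tris(triethylsilyloxy)daucan-2-yl acetate
Product: 22 8,9-epoxy-4,6,10-trihydroxydaucan-2-yl acetate
Conditions: HF·pyridine, pyridine, THF, 0 °C
Reagents that add atoms: none
Why: Buffered fluoride desilylation cleaves the three triethylsilyl ethers without acid strong enough to open the oxirane or base strong enough to move the acetate.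

Step 15
Reactants: 22 8,9-epoxy-4,6,10-trihydroxydaucan-2-yl acetate; 23 3,4-dimethoxybenzoyl chloride
Product: 24 (1R,2S,4R,5R,6R,8R,9R,10R)-2-acetoxy-8,9-epoxy-4,10-dihydroxydaucan-6-yl 3,4-dimethoxybenzoate
Conditions: 23 (1.1 equiv), Et3N, DMAP (cat.), CH2Cl2, 0 °C
Reagents that add atoms: none
Why: DMAP-catalysed esterification with the acid chloride should take the C6 hydroxyl because the C4 hydroxyl is tertiary and the C10 hydroxyl is neopentylic, flanked by quaternary C1 and the oxirane.

Compound list

1 | 3-methylbut-1-yne | CC(C)C#C | starting material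
2 | 4-methylpent-2-ynal | CC(C)C#CC=O | intermediate
3 | (E)-crotylboronic acid pinacol ester | C/C=C/CB1OC(C)(C)C(C)(C)O1 | starting material
4 | (3S,4S)-3,7-dimethyloct-1-en-5-yn-4-ol | CC(C)C#C[C@@H](O)[C@@H](C)C=C | intermediate
5 | (1R,4S,5S)-4-methyl-1-(propan-2-yl)bicyclo[3.1.0]hexan-3-one | C[C@@H]1C(=O)C[C@@]2([C@H]1C2)C(C)C | intermediate
6 | {[2-hydroxy-5-methyl-4-oxo-2-(propan-2-yl)cyclopentyl]methyl}mercury chloride, hydroxyl and methyl both trans to the CH2Hg group | Cl[Hg]C[C@H]1[C@H](C)C(=O)C[C@@]1(O)C(C)C | intermediate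
7 | (1R,4S,5R)-5-(hydroxymethyl)-4-methyl-1-(propan-2-yl)cyclopentane-1,3-diol, both C3 epimers | OC[C@H]1[C@H](C)C(O)C[C@@]1(O)C(C)C | intermediate
8 | (1S,2R,5S)-2-hydroxy-5-methyl-4-oxo-2-(propan-2-yl)cyclopentane-1-carbaldehyde | O=C[C@H]1[C@H](C)C(=O)C[C@@]1(O)C(C)C | intermediate
9 | methyl (3R)-3-[(1R,2R,5S)-2-hydroxy-5-methyl-4-oxo-2-(propan-2-yl)cyclopentyl]-3-(trimethylsilyloxy)propanoate | COC(=O)C[C@@H](O[Si](C)(C)C)[C@H]1[C@H](C)C(=O)C[C@@]1(O)C(C)C | intermediate
10 | methyl (3R)-3-hydroxy-3-[(1R,2R,5S)-2-hydroxy-5-methyl-4-oxo-2-(propan-2-yl)cyclopentyl]propanoate | COC(=O)C[C@@H](O)[C@H]1[C@H](C)C(=O)C[C@@]1(O)C(C)C | intermediate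
11 | methyl (3R)-3-[(1R,5R)-2-methyl-5-(propan-2-yl)-3,5-bis(triethylsilyloxy)cyclopent-2-en-1-yl]-3-(triethylsilyloxy)propanoate | COC(=O)C[C@@H](O[Si](CC)(CC)CC)[C@H]1C(C)=C(O[Si](CC)(CC)CC)C[C@@]1(O[Si](CC)(CC)CC)C(C)C | intermediate
12 | (3R)-N-methoxy-N-methyl-3-[(1R,5R)-2-methyl-5-(propan-2-yl)-3,5-bis(triethylsilyloxy)cyclopent-2-en-1-yl]-3-(triethylsilyloxy)propanamide | CON(C)C(=O)C[C@@H](O[Si](CC)(CC)CC)[C@H]1C(C)=C(O[Si](CC)(CC)CC)C[C@@]1(O[Si](CC)(CC)CC)C(C)C | intermediate
13 | (4R)-4-[(1R,5R)-2-methyl-5-(propan-2-yl)-3,5-bis(triethylsilyloxy)cyclopent-2-en-1-yl]-4-(triethylsilyloxy)butan-2-one | CC(=O)C[C@@H](O[Si](CC)(CC)CC)[C@H]1C(C)=C(O[Si](CC)(CC)CC)C[C@@]1(O[Si](CC)(CC)CC)C(C)C | intermediate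
14 | diphenyl sulfide | c1ccc(cc1)Sc1ccccc1 | starting material
15 | 2-bromo-1,1-dimethoxyethane | COC(CBr)OC | starting material
16 | (2,2-dimethoxyethyl)diphenylsulfonium trifluoromethanesulfonate | COC(C[S+](c1ccccc1)c1ccccc1)OC.[O-]S(=O)(=O)C(F)(F)F | intermediate
17 | (2-oxoethyl)diphenylsulfonium trifluoromethanesulfonate | O=CC[S+](c1ccccc1)c1ccccc1.[O-]S(=O)(=O)C(F)(F)F | intermediate
18 | aldol adduct: cyclopentanone whose C1 carries CH3 and the (R)-CH(OSiEt3)CH2S(+)Ph2 group trans to the C5 side chain, triflate salt | CC(=O)C[C@@H](O[Si](CC)(CC)CC)[C@H]1[C@](C)([C@@H](O[Si](CC)(CC)CC)C[S+](c2ccccc2)c2ccccc2)C(=O)C[C@@]1(O[Si](CC)(CC)CC)C(C)C.[O-]S(=O)(=O)C(F)(F)F | intermediate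
19 | 8,9-epoxy-4,6,10-tris(triethylsilyloxy)daucan-2-one, centres as in 24 | CC[Si](CC)(CC)O[C@@H]2C[C@@]3(C)O[C@@H]3[C@H](O[Si](CC)(CC)CC)[C@]3(C)C(=O)C[C@@](O[Si](CC)(CC)CC)(C(C)C)[C@@H]23 | intermediate
20 | 8,9-epoxy-4,6,10-tris(triethylsilyloxy)daucan-2-ol, hydroxyl cis to CH3-1 | CC[Si](CC)(CC)O[C@@H]2C[C@@]3(C)O[C@@H]3[C@H](O[Si](CC)(CC)CC)[C@]3(C)[C@@H](O)C[C@@](O[Si](CC)(CC)CC)(C(C)C)[C@@H]23 | intermediate
21 | 8,9-epoxy-4,6,10-tris(triethylsilyloxy)daucan-2-yl acetate | CC[Si](CC)(CC)O[C@@H]2C[C@@]3(C)O[C@@H]3[C@H](O[Si](CC)(CC)CC)[C@]3(C)[C@@H](OC(C)=O)C[C@@](O[Si](CC)(CC)CC)(C(C)C)[C@@H]23 | intermediate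
22 | 8,9-epoxy-4,6,10-trihydroxydaucan-2-yl acetate | O[C@@H]2C[C@@]3(C)O[C@@H]3[C@H](O)[C@]3(C)[C@@H](OC(C)=O)C[C@@](O)(C(C)C)[C@@H]23 | intermediate
23 | 3,4-dimethoxybenzoyl chloride | COc1ccc(C(=O)Cl)cc1OC | starting material
24 | (1R,2S,4R,5R,6R,8R,9R,10R)-2-acetoxy-8,9-epoxy-4,10-dihydroxydaucan-6-yl 3,4-dimethoxybenzoate | COc1ccc(C(=O)O[C@@H]2C[C@@]3(C)O[C@@H]3[C@H](O)[C@]3(C)[C@@H](OC(C)=O)C[C@@](O)(C(C)C)[C@@H]23)cc1OC | target

Total step count: 15. Longest linear sequence: 13 (steps 1–8 and 11–15). Steps 9 and 10 are a two-step side branch.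

Steps most likely to fail

**Step 11.**
- Risks: loss of silanolate from the beta-silyloxy ylide, proton transfer from the two ketones to the ylide, or addition of C1 to C8 within the molecule may outrun the intended sequence. Facial control in the ring closure may also be weak.
- Fallback: it sets out from 13, uses known chemistry only, and makes the two bonds one after the other.
- A Mukaiyama aldol addition of 13 to acrolein (Et3SiOTf cat., CH2Cl2, −78 °C) would give the vinyl carbinol silyl ether F1.
- Wittig methylenation with Ph3P=CH2 would take the unhindered methyl ketone and give the diene F2.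
- Ring-closing metathesis with the second-generation Grubbs catalyst would give the cycloheptene ketone F3.
- NaBH4, then Ac2O/DMAP, then HF·pyridine would lead through the cycloheptene alcohol F4 and the cycloheptene acetate F5 to the allylic alcohol triol F6.
- Hydroxyl-directed epoxidation with VO(acac)2 and t-BuOOH, guided by the C10 and C6 hydroxyls on the same face, would bring the material back to the route at 22.

**Step 4.**
- Risks: mercuration at the enolisable positions of the ketone, capture of water with poor regiocontrol, or reduction of the C6 radical in place of its oxygenation may erode the conversion.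
- Fallback: it sets out from 5 and avoids both the metal and the redox detour.
- N-iodosuccinimide in aqueous acetone would open the cyclopropane by the same anti rule to the iodohydrin ketone F7.
- A Kornblum-type oxidation (AgBF4, DMSO, then Et3N) would turn the primary iodide into the aldehyde, so that the route is rejoined at 8.

**Step 15.**
- Risks: acylation may fail to discriminate between the C6 and C10 hydroxyls, or an acyl group may migrate under the basic conditions.
- Fallback: it sets out from 21 and replaces inherent selectivity by protecting-group differentiation.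
- Mild methanolysis (pyridinium p-toluenesulfonate, MeOH, 0 °C) would cleave only the least hindered secondary silyl ether and give the C6 alcohol F8.
- Esterification with 23 would give the bis(silyl) veratrate F9.
- HF·pyridine would then deliver 24 directly.

Further compounds

F1 | step 11 | vinyl carbinol silyl ether (acrolein aldol adduct of 13) | CC(=O)C[C@@H](O[Si](CC)(CC)CC)[C@H]1[C@](C)([C@@H](O[Si](CC)(CC)CC)C=C)C(=O)C[C@@]1(O[Si](CC)(CC)CC)C(C)C
F2 | step 11 | diene (methylenated F1) | C=C(C)C[C@@H](O[Si](CC)(CC)CC)[C@H]1[C@](C)([C@@H](O[Si](CC)(CC)CC)C=C)C(=O)C[C@@]1(O[Si](CC)(CC)CC)C(C)C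
F3 | step 11 | cycloheptene ketone, 4,6,10-tris(triethylsilyloxy)dauc-8-en-2-one | CC[Si](CC)(CC)O[C@@H]2CC(C)=C[C@H](O[Si](CC)(CC)CC)[C@]3(C)C(=O)C[C@@](O[Si](CC)(CC)CC)(C(C)C)[C@@H]23
F4 | step 11 | cycloheptene alcohol, 4,6,10-tris(triethylsilyloxy)dauc-8-en-2-ol | CC[Si](CC)(CC)O[C@@H]2CC(C)=C[C@H](O[Si](CC)(CC)CC)[C@]3(C)[C@@H](O)C[C@@](O[Si](CC)(CC)CC)(C(C)C)[C@@H]23
F5 | step 11 | cycloheptene acetate, 4,6,10-tris(triethylsilyloxy)dauc-8-en-2-yl acetate | CC[Si](CC)(CC)O[C@@H]2CC(C)=C[C@H](O[Si](CC)(CC)CC)[C@]3(C)[C@@H](OC(C)=O)C[C@@](O[Si](CC)(CC)CC)(C(C)C)[C@@H]23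
F6 | step 11 | allylic alcohol triol, 4,6,10-trihydroxydauc-8-en-2-yl acetate | O[C@@H]2CC(C)=C[C@H](O)[C@]3(C)[C@@H](OC(C)=O)C[C@@](O)(C(C)C)[C@@H]23
F7 | step 4 | iodohydrin ketone, 3-hydroxy-4-(iodomethyl)-5-methyl-3-(propan-2-yl)cyclopentan-1-one | IC[C@H]1[C@H](C)C(=O)C[C@@]1(O)C(C)C
F8 | step 15 | C6 alcohol, 8,9-epoxy-6-hydroxy-4,10-bis(triethylsilyloxy)daucan-2-yl acetate | O[C@@H]2C[C@@]3(C)O[C@@H]3[C@H](O[Si](CC)(CC)CC)[C@]3(C)[C@@H](OC(C)=O)C[C@@](O[Si](CC)(CC)CC)(C(C)C)[C@@H]23
F9 | step 15 | bis(silyl) veratrate, 2-acetoxy-8,9-epoxy-4,10-bis(triethylsilyloxy)daucan-6-yl 3,4-dimethoxybenzoate | COc1ccc(C(=O)O[C@@H]2C[C@@]3(C)O[C@@H]3[C@H](O[Si](CC)(CC)CC)[C@]3(C)[C@@H](OC(C)=O)C[C@@](O[Si](CC)(CC)CC)(C(C)C)[C@@H]23)cc1OC
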